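**Retrosynthetic overview**
- The depside ester bond between the C1 carbonyl of ring A (the acyl ring) and O4 of ring B (the ring with the free carboxyl) is cut first, after two benzyl groups are put on. This gives a ring A acid and a ring B phenol.
- The strategy rests on ring A. Its C6 propyl group and C1 carboxyl carbon sit on adjacent ring atoms, C1 is flanked on the other side by the C2 oxygen, and a second oxygen sits at C4. This is the pattern left when a carbon nucleophile and a carbon electrophile add across the C1–C6 triple bond of 3,5-dimethoxybenzyne.
- Ring A therefore comes in one flask from 1-fluoro-3,5-dimethoxybenzene, propyllithium and carbon dioxide. Chelation-controlled cleavage of the C2 methyl ether and benzyl protection follow.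
- Ring B comes from olivetol by carboxylation, benzyl ester formation, temporary allylation at O4 and methylation at O2.
- No ring is formed, since both benzene rings are purchased. Ring A is substituted in steps 1–5 and ring B in steps 6–10, and coupling and hydrogenolysis follow.

Key step: step 2

Remark on the chemistry: the target has no stereocentre and no stereogenic double bond, so no stereodescriptors are needed. Each ring is numbered from the carbon that bears its carbonyl group (C1).

**Step 1**
Reactants: 1 1-chloropropane
Product: 2 propyllithium (filtered, titrated pentane solution)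
Conditions: Li (1% Na, 2.3 equiv), pentane, reflux, Ar; filter, titrate
Reagents that add atoms: lithium metal, [Li]
Why: Reductive lithiation of a primary alkyl chloride by lithium metal is the standard preparation of n-alkyllithiums, and the hydrocarbon solvent allows the lithium chloride to be filtered off.

**Step 2**
Reactants: 2 propyllithium; 3 1-fluoro-3,5-dimethoxybenzene; 4 carbon dioxide
Product: 9 2,4-dimethoxy-6-propylbenzoic acid, via 2-fluoro-4,6-dimethoxyphenyllithium 5 (not isolated), via 3,5-dimethoxybenzyne 6 (not isolated), via 2,4-dimethoxy-6-propylphenyllithium 7 (not isolated), via lithium 2,4-dimethoxy-6-propylbenzoate 8 (not isolated)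
Conditions: 2 (2.5 equiv), THF–pentane, −78 °C, 1.5 h; warm to −15 °C, 1.5 h; recool to −78 °C, cannulate into THF saturated with dry 4; 2 M HCl
Reagents that add atoms: none
Why: Directed ortho-lithiation, aryne carbolithiation and carboxylation run in sequence: at −78 °C the first equivalent of 2 should remove the most acidic ring proton of 3, the one flanked by fluorine and a methoxy group (the two such positions are equivalent by symmetry), and on warming 5 loses lithium fluoride to give 6, the only aryne that 3 can form. A second equivalent of 2 adds to the strained triple bond at the carbon remote from the neighbouring methoxy group, because the inductive pull of that oxygen distorts the aryne so that the far carbon is the more electrophilic one and the charge develops beside oxygen, where induction and Li–O coordination stabilise it; this makes the C6–propyl bond and gives 7. Trapping of 7 with 4 makes the C1–carboxyl bond, and acid frees 9 from 8. The closest known reaction type is the reaction of fluoroanisoles with n-alkyllithiums followed by carbonation, which gives 6-alkyl-2-methoxybenzoic acids. No ring is closed and no stereocentre is formed; the step needs site selectivity in the lithiation, secured by the acidifying fluorine at low temperature (the position between the two methoxy groups is expected to be metalated only at higher temperature), and regioselectivity in the addition, secured by the methoxy group next to the triple bond. Full metalation before warming leaves no proton source for 7, the excess of 2 should outrun 5 and 7 as nucleophiles towards 6, and inverse addition to excess 4 suppresses ketone formation.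

**Step 3**
Reactants: 9 2,4-dimethoxy-6-propylbenzoic acid
Product: 11 2-hydroxy-4-methoxy-6-propylbenzoic acid, via cyclic chloroborate 10 (not isolated)
Conditions: BCl3 (1 M in CH2Cl2, 2.5 equiv), CH2Cl2, −78 → 0 °C; ice–water
Reagents that add atoms: none
Why: In this chelation-controlled Lewis-acid ether cleavage, boron binds the carboxyl oxygen and the adjacent C2 methoxy oxygen in a six-membered chelate, chloride removes that methyl group by SN2 attack, and the unchelated C4 methoxy group should survive at or below 0 °C.

**Step 4**
Reactants: 11 2-hydroxy-4-methoxy-6-propylbenzoic acid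
Product: 12 benzyl 2-(benzyloxy)-4-methoxy-6-propylbenzoate
Conditions: BnBr (2.5 equiv), K2CO3 (3 equiv), DMF, rt then 60 °C
Reagents that add atoms: benzyl bromide, BrCc1ccccc1
Why: In this double Williamson-type O-alkylation the carboxylate is benzylated first at room temperature, which removes the danger of decarboxylation, and the hydrogen-bonded phenol follows on warming.

**Step 5**
Reactants: 12 benzyl 2-(benzyloxy)-4-methoxy-6-propylbenzoate
Product: 14 2-(benzyloxy)-4-methoxy-6-propylbenzoic acid, via potassium 2-(benzyloxy)-4-methoxy-6-propylbenzoate 13 (not isolated)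
Conditions: KOH (10 equiv), DMSO–H2O 4:1, 100 °C; cold 2 M HCl
Reagents that add atoms: potassium hydroxide, [K+].[OH-]
Why: Saponification of a di-ortho-substituted benzoate needs poorly solvated hydroxide, which aqueous DMSO supplies, and the aryl benzyl and methyl ethers are inert to base.

**Step 6**
Reactants: 15 olivetol (5-pentylbenzene-1,3-diol)
Product: 17 olivetolic acid (2,4-dihydroxy-6-pentylbenzoic acid), via magnesium olivetolate chelate 16 (not isolated)
Conditions: MeOMgOCO2Me (2 M in DMF, 4 equiv), 120 °C, Ar; cold 2 M HCl
Reagents that add atoms: methylmagnesium carbonate, COC(=O)O[Mg]OC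
Why: In this Stiles carboxylation (Kolbe–Schmitt type) the magnesium phenoxide delivers carbon dioxide to an ortho carbon, the product is held as chelate 16, which pulls the equilibrium forward, and attack para to the second hydroxyl gives the 2,4-dihydroxy-6-pentyl pattern.

**Step 7**
Reactants: 17 olivetolic acid
Product: 18 benzyl 2,4-dihydroxy-6-pentylbenzoate
Conditions: BnBr (1.05 equiv), KHCO3 (1.2 equiv), DMF, rt
Reagents that add atoms: benzyl bromide, BrCc1ccccc1
Why: Hydrogen carbonate ionises only the carboxylic acid, so SN2 alkylation of the carboxylate gives the ester and leaves both phenols free.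

**Step 8**
Reactants: 18 benzyl 2,4-dihydroxy-6-pentylbenzoate
Product: 19 benzyl 4-(allyloxy)-2-hydroxy-6-pentylbenzoate
Conditions: allyl bromide (1.05 equiv), K2CO3 (1.1 equiv), acetone, rt → 45 °C
Reagents that add atoms: allyl bromide, C=CCBr
Why: Williamson etherification should take place at the C4 hydroxyl alone, because the C2 hydroxyl is locked in a hydrogen bond to the ester carbonyl and is much less nucleophilic.

**Step 9**
Reactants: 19 benzyl 4-(allyloxy)-2-hydroxy-6-pentylbenzoate
Product: 20 benzyl 4-(allyloxy)-2-methoxy-6-pentylbenzoate
Conditions: MeI (3 equiv), K2CO3 (3 equiv), DMF, 45 °C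
Reagents that add atoms: methyl iodide, CI
Why: With O4 blocked, excess methyl iodide and carbonate in a dipolar aprotic solvent force Williamson methylation of the chelated C2 hydroxyl, and the hindered benzyl ester and the allyl ether are inert.

**Step 10**
Reactants: 20 benzyl 4-(allyloxy)-2-methoxy-6-pentylbenzoate
Product: 21 benzyl 4-hydroxy-2-methoxy-6-pentylbenzoate
Conditions: Pd(PPh3)4 (5 mol %), morpholine (5 equiv), THF, rt
Reagents that add atoms: none
Why: In this Tsuji–Trost deallylation zerovalent palladium ionises the allyl–oxygen bond, helped by the ester-stabilised phenoxide leaving group, morpholine takes up the allyl group, and the benzyl ester is not touched.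

**Step 11**
Reactants: 14 2-(benzyloxy)-4-methoxy-6-propylbenzoic acid; 21 benzyl 4-hydroxy-2-methoxy-6-pentylbenzoate
Product: 23 benzyl 4-{[2-(benzyloxy)-4-methoxy-6-propylbenzoyl]oxy}-2-methoxy-6-pentylbenzoate, via aroyl trifluoroacetate 22 (not isolated)
Conditions: (CF3CO)2O (5 equiv), toluene, 0 °C → rt
Reagents that add atoms: none
Why: In this mixed-anhydride depside esterification the electron-rich, di-ortho-substituted aroyl trifluoroacetate reacts with strong acylium character, which avoids the steric barrier to tetrahedral addition, and it acylates the only free hydroxyl, that at C4 of 21.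

**Step 12**
Reactants: 23 benzyl 4-{[2-(benzyloxy)-4-methoxy-6-propylbenzoyl]oxy}-2-methoxy-6-pentylbenzoate
Product: 24 4-[(2-hydroxy-4-methoxy-6-propylbenzoyl)oxy]-2-methoxy-6-pentylbenzoic acid (CNP0522224.0)
Conditions: H2 (1 atm), 10% Pd/C, EtOAc, rt
Reagents that add atoms: none
Why: Catalytic hydrogenolysis cleaves both benzylic C–O bonds (the ether on ring A and the ester on ring B) under neutral conditions that leave the base-sensitive depside ester and the methyl ethers intact.

**Compound list**
1 | 1-chloropropane | CCCCl | starting material
2 | propyllithium | [Li]CCC | intermediate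
3 | 1-fluoro-3,5-dimethoxybenzene | COc1cc(F)cc(OC)c1 | starting material
4 | carbon dioxide | O=C=O | starting material
5 | 2-fluoro-4,6-dimethoxyphenyllithium | [Li]c1c(F)cc(OC)cc1OC | intermediate
6 | 3,5-dimethoxybenzyne | COC1=CC(OC)=CC#C1 | intermediate
7 | 2,4-dimethoxy-6-propylphenyllithium | [Li]c1c(CCC)cc(OC)cc1OC | intermediate
8 | lithium 2,4-dimethoxy-6-propylbenzoate | CCCc1cc(OC)cc(OC)c1C(=O)[O-].[Li+] | intermediate
9 | 2,4-dimethoxy-6-propylbenzoic acid | CCCc1cc(OC)cc(OC)c1C(=O)O | intermediate
10 | 2-chloro-7-methoxy-5-propyl-4H-1,3,2-benzodioxaborinin-4-one | CCCc1cc(OC)cc2OB(Cl)OC(=O)c12 | intermediate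
11 | 2-hydroxy-4-methoxy-6-propylbenzoic acid | CCCc1cc(OC)cc(O)c1C(=O)O | intermediate
12 | benzyl 2-(benzyloxy)-4-methoxy-6-propylbenzoate | CCCc1cc(OC)cc(OCc2ccccc2)c1C(=O)OCc1ccccc1 | intermediate
13 | potassium 2-(benzyloxy)-4-methoxy-6-propylbenzoate | CCCc1cc(OC)cc(OCc2ccccc2)c1C(=O)[O-].[K+] | intermediate
14 | 2-(benzyloxy)-4-methoxy-6-propylbenzoic acid | CCCc1cc(OC)cc(OCc2ccccc2)c1C(=O)O | intermediate
15 | olivetol | CCCCCc1cc(O)cc(O)c1 | starting material
16 | magnesium 4-hydroxy-2-oxido-6-pentylbenzoate | CCCCCc1cc(O)cc([O-])c1C(=O)[O-].[Mg+2] | intermediate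
17 | olivetolic acid (2,4-dihydroxy-6-pentylbenzoic acid) | CCCCCc1cc(O)cc(O)c1C(=O)O | intermediate
18 | benzyl 2,4-dihydroxy-6-pentylbenzoate | CCCCCc1cc(O)cc(O)c1C(=O)OCc1ccccc1 | intermediate
19 | benzyl 4-(allyloxy)-2-hydroxy-6-pentylbenzoate | CCCCCc1cc(OCC=C)cc(O)c1C(=O)OCc1ccccc1 | intermediate
20 | benzyl 4-(allyloxy)-2-methoxy-6-pentylbenzoate | CCCCCc1cc(OCC=C)cc(OC)c1C(=O)OCc1ccccc1 | intermediate
21 | benzyl 4-hydroxy-2-methoxy-6-pentylbenzoate | CCCCCc1cc(O)cc(OC)c1C(=O)OCc1ccccc1 | intermediate
22 | 2-(benzyloxy)-4-methoxy-6-propylbenzoic trifluoroacetic anhydride | CCCc1cc(OC)cc(OCc2ccccc2)c1C(=O)OC(=O)C(F)(F)F | intermediate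
23 | benzyl 4-{[2-(benzyloxy)-4-methoxy-6-propylbenzoyl]oxy}-2-methoxy-6-pentylbenzoate | CCCCCc1cc(OC(=O)c2c(OCc3ccccc3)cc(OC)cc2CCC)cc(OC)c1C(=O)OCc1ccccc1 | intermediate
24 | 4-[(2-hydroxy-4-methoxy-6-propylbenzoyl)oxy]-2-methoxy-6-pentylbenzoic acid | CCCCCc1cc(OC(=O)c2c(O)cc(OC)cc2CCC)cc(OC)c1C(=O)O | target

**Totals**
Total step count: 12.
Longest linear sequence: 7 steps (1, 2, 3, 4, 5, 11, 12). The ring B branch (6, 7, 8, 9, 10, 11, 12) has the same length.

**Steps most likely to fail**

Step 2.
- Several processes could lower the outcome:
  - metalation between the two methoxy groups, a dead end that cannot lose lithium fluoride;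
  - attack of the aryllithiums on the aryne, which couples two arenes;
  - a second lithiation of the ring before carbonation;
  - premature protonation.
- The fallback abandons the aryne and makes the two bonds one at a time.
- It sets out from 1, which magnesium in THF converts into propylmagnesium chloride F1.
- Kumada–Corriu coupling of F1 with purchased 1-chloro-3,5-dimethoxybenzene under NiCl2(dppp) should give 1,3-dimethoxy-5-propylbenzene F2.
- Vilsmeier–Haack formylation (POCl3, DMF) para to one methoxy group and next to the propyl group should give 2,4-dimethoxy-6-propylbenzaldehyde F3.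
- Pinnick oxidation (NaClO2, NaH2PO4, 2-methyl-2-butene, t-BuOH–H2O) comes back to the route at 9.

Step 6.
- The carboxylation is reversible and may stop short of completion.
- It may also take place between the two hydroxyls, and the acid may decarboxylate during work-up.
- The fallback brings in the carbon as an aldehyde and sets out from 15.
- Vilsmeier–Haack formylation (POCl3, DMF) should give 2,4-dihydroxy-6-pentylbenzaldehyde F4.
- Allyl bromide and K2CO3 in acetone alkylate the unchelated hydroxyl to give 4-(allyloxy)-2-hydroxy-6-pentylbenzaldehyde F5.
- MeI and K2CO3 in DMF give 4-(allyloxy)-2-methoxy-6-pentylbenzaldehyde F6.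
- Pinnick oxidation with 2-methyl-2-butene as scavenger gives 4-(allyloxy)-2-methoxy-6-pentylbenzoic acid F7.
- BnBr with KHCO3 in DMF comes back to the route at 20.

Step 11.
- Acyl transfer from the hindered acid may be slow.
- The ortho benzyl ether may be lost in the acidic medium, and ring B may be acylated on carbon.
- The fallback drops the protecting group on ring A, and with it steps 4 and 5, and changes the mode of activation.
- It sets out from 11 and 21, which are condensed with N,N'-dicyclohexylcarbodiimide in dry toluene at room temperature. The C2 hydroxyl of 11 is held by its hydrogen bond to the carboxyl group and should not compete.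
- This should give benzyl 4-[(2-hydroxy-4-methoxy-6-propylbenzoyl)oxy]-2-methoxy-6-pentylbenzoate F8.
- Hydrogenolysis of F8 (H2, Pd/C, EtOAc) comes back to the route at 24.

**Further compounds**
F1 | step 2 | propylmagnesium chloride | CCC[Mg]Cl
F2 | step 2 | 1,3-dimethoxy-5-propylbenzene | CCCc1cc(OC)cc(OC)c1
F3 | step 2 | 2,4-dimethoxy-6-propylbenzaldehyde | CCCc1cc(OC)cc(OC)c1C=O
F4 | step 6 | 2,4-dihydroxy-6-pentylbenzaldehyde | CCCCCc1cc(O)cc(O)c1C=O
F5 | step 6 | 4-(allyloxy)-2-hydroxy-6-pentylbenzaldehyde | CCCCCc1cc(OCC=C)cc(O)c1C=O
F6 | step 6 | 4-(allyloxy)-2-methoxy-6-pentylbenzaldehyde | CCCCCc1cc(OCC=C)cc(OC)c1C=O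
F7 | step 6 | 4-(allyloxy)-2-methoxy-6-pentylbenzoic acid | CCCCCc1cc(OCC=C)cc(OC)c1C(=O)O
F8 | step 11 | benzyl 4-[(2-hydroxy-4-methoxy-6-propylbenzoyl)oxy]-2-methoxy-6-pentylbenzoate | CCCCCc1cc(OC(=O)c2c(O)cc(OC)cc2CCC)cc(OC)c1C(=O)OCc1ccccc1
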